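## The problem

Compound 21 is the 7-O-ether of isofraxidin with a bicyclic sesquiterpene alcohol, 3β-acetoxy-9-epi-drim-7-en-11-ol. The terpene is a trans-fused decalin (rings A and B) with four stereocentres, C3, C5, C9 and C10, on a 4,4,10-trimethyl framework. The unusual centre is C9: its CH2O arm (C11) is axial and anti to the angular C10 methyl group, the opposite of what polyene cyclisation or the common drimane pool delivers. C9 and the quaternary C10 therefore have to be made together and on purpose. Once C10 exists it can control the rest: the trans fusion at C5 is the equilibrium outcome if C5 is made epimerisable, and the axial β-methyl groups on C4 and C10 steer hydride to the α-face of a C3 ketone, giving the 3β-alcohol. C9 cannot be corrected later, because its hydrogen is allylic to C7=C8 and acid moves that olefin to C8=C9; strong acid is therefore excluded late in the route. The coumarin lactone tolerates neither hydroxide nor strong hydride donors, the acetate is base-labile, and the C11–O bond must be made at a β-branched, axial primary carbon. What allows a short route is ring B itself: the one-carbon arm on C9 and the methyl group on C8 next to C7=C8 are the footprint of a buta-2,3-dienoyl unit added across a diene C7=C6–C5=C10, with C12 arriving as an exocyclic methylene.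

## Retrosynthesis

**Acetate and aryl ether.** Removing the acetate (21 ⇒ 20) and cutting the C11–O bond separates the terpene from isofraxidin 18. This cut keeps a commercial, fully substituted phenol intact and places the only hindered substitution at a CH2 group with no stereochemistry to lose. The forward coupling must pick the primary C11–OH among other hydroxyls and avoid base and hydride once the lactone is attached. A redox condensation does both, so the partner can be the unprotected triol 17 (giving 19).

**The C6 oxygen.** Between 20 and 19 an extra hydroxyl is added at C6 in the retrosynthetic direction. Triol 17 comes from enedione 16 by one hydride reduction that also sets the 3β-alcohol. In 16 the C6 carbonyl solves both remaining ring B problems: it makes C5 epimerisable, so the trans fusion is reached by equilibration, and it draws an exocyclic C8=C12 olefin to C7=C8 and not to C8=C9. The price is one deoxygenation (19 → 20), which asks that an allyl cation over C6–C8 take hydride at C6 only.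

**Unmasking.** Enedione 16 is the hydrolysed and isomerised form of 14, in which the C3 ketone is a dioxolane, the C6 ketone a silyl enol ether (C5=C6) and the C8 methyl still an exocyclic methylene. No skeletal bond changes. Alcohol 14 comes from imide 13 by reduction of the C11 acyl group, placed before the unmasking because C9–H of 13 lies between the imide carbonyl and the C8 olefin.

**Ring B by cycloaddition.** Adduct 13 is cut at C7–C8 and C9–C10 into the ring A diene 7 and the allenoyl imide 12.
- Against cutting C5–C10 or C8–C9, this pair of bonds divides the molecule into two achiral pieces of similar size and creates C9 and C10 in one event.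
- A diene with a bare vinyl group would make the same bonds, but its adduct would hold two ring B olefins that no reduction can tell apart in the needed sense: C5=C6, wedged between C4 and C10, is the least accessible. The silyloxy group on C6 of 7 removes this problem, raises the reactivity of a twisted tetrasubstituted diene and reinforces the regiochemistry.
- The forward reaction must deliver regiochemistry (C9 to C10), endo orientation (C11 anti to the C10 methyl) and one enantiomer. The last is asked of a chiral divalent copper bis(oxazoline) catalyst that chelates the imide.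

**Fragments.** Diene 7 is the silyl enol ether of methyl ketone 6, which comes from enol triflate 4 by cross-coupling with an acetyl anion equivalent. Triflate 4 comes from ketone 3, the methylation product of mono-ketal 2 of dione 1. Imide 12 is the acylation product of oxazolidinone 9 with acid 8, with alkyne-to-allene isomerisation.

## Roads not taken

**Alternative 1:** The cut is C5–C10 and C8–C9, closing both rings at once. The forward key step is a thermal intramolecular Diels–Alder reaction of an open-chain (Z)-enoate tethered to a 2-silyloxydiene, giving silyl enol ether A1.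
- Merits: C5, C9 and C10 arise in one step under substrate control from a C3 silyl ether, and the trans fusion comes directly. This is better than the chosen plan, which reaches C5 by equilibration and relies on a catalytic step not yet shown on this diene.
- Weak points: the triene needs a stereodefined trisubstituted (Z)-enoate, a stereodefined diene, a gem-dimethyl tether and an enantioselectively made C3 centre, so the linear sequence is long. The cycloaddition must form a quaternary carbon from a β,β-disubstituted enoate, which needs temperatures at which Z/E isomerisation and hydrogen shifts of the dienol ether compete. A1 then needs its C7 oxygen turned into C7=C8 through a regioselective enol triflate and its reduction.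
- Comparison: the redox overhead is similar to the C6 detour here. The chosen plan offers convergence, a five-step diene from a commercial dione, and absolute configuration from a catalyst instead of an early asymmetric step.

**Alternative 2:** No skeletal bond is cut; the temporary O7–C11 acyl bond is used. Methoxide would equilibrate C9 of a normal-configured 7α-hydroxy 11-ester, and only the 9α-epimer can reach O7, so it is trapped as the bridging lactone A2.
- Merits: C9 is fixed by a self-correcting thermodynamic event, which is more certain than any kinetic cycloaddition. The chosen plan sets C9 kinetically and must guard it through step 9.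
- Weak points: the substrate must already hold the 3β-oxygen, the 7α-hydroxyl and the C8 methyl centre. Common drimanes lack the C3 oxygen, so the decalin still has to be built and oxidised. After lactonisation come reduction, differentiation of two hydroxyls and a regioselective dehydration toward C8, all of which only adjust oxidation state.
- Comparison: more reliable at C9, but clearly longer and with a risky elimination.

**Alternative 3:** The cut is C4a–C8a of the coumarin. Thermolysis of a 4-alkenyl-4-methoxycyclobutenone bearing the terpenyl ether (4π opening, 6π closure) would give the pentasubstituted phenol acetal A3, followed by pyranone annulation.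
- Merits: the C11–O bond is made by alkoxide addition–elimination at an sp2 carbon, not by substitution at hindered C11. This is better than the Mitsunobu step here, and the arene substitution pattern is unambiguous.
- Weak points: the key step is spent on a part that can be bought as isofraxidin 18. The decalin stereochemistry is left unanswered, the same terpene alcohol is still needed, and several steps are added.
- Comparison: the chosen plan accepts a demanding etherification, with a fallback, in return for a short endgame from a commercial phenol.

Key step: step 7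

## Remarks

- Drimane numbering is used for all bicyclic compounds (C1–C10 decalin, C11 on C9, C12 on C8, C15 on C10); α is the face opposite the C10 methyl group.
- The diene carries a silyloxy group on C6 that takes no part in bond formation; the bonds made and the ring closed in step 7 are those of the parent vinylcyclohexene.
- The (R,R) ligand is chosen from the square-planar s-cis chelate model of divalent copper bis(oxazoline)–imide complexes; if the allenoyl chelate responds in the opposite sense, the (S,S) ligand is used and nothing else changes.
- t-Bu-box is 2,2′-(propane-2,2-diyl)bis(4-tert-butyl-4,5-dihydrooxazole).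

## Route

Step 1
Reactants: 1 2,2-dimethylcyclohexane-1,3-dione
Product: 2 6,6-dimethyl-1,4-dioxaspiro[4.5]decan-7-one
Conditions: HOCH2CH2OH (1.1 equiv), p-TsOH·H2O (cat.), benzene, reflux, azeotropic removal of water
Reagents that add atoms: ethane-1,2-diol, OCCO
Why: Acid-catalysed mono-ketalisation; once one dioxolane is in place the second carbonyl is flanked by the quaternary carbon and the ketal, so the bis-ketal should form slowly.

Step 2
Reactants: 2 6,6-dimethyl-1,4-dioxaspiro[4.5]decan-7-one
Product: 3 6,6,8-trimethyl-1,4-dioxaspiro[4.5]decan-7-one (racemic)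
Conditions: LiN(i-Pr)2, THF, −78 °C; MeI, −78 → 0 °C
Reagents that add atoms: iodomethane, CI
Why: Lithium enolate alkylation; only C8 is enolisable, so the regiochemistry is fixed, and the new stereocentre is erased in step 3.

Step 3
Reactants: 3 6,6,8-trimethyl-1,4-dioxaspiro[4.5]decan-7-one
Product: 4 6,6,8-trimethyl-1,4-dioxaspiro[4.5]dec-7-en-7-yl trifluoromethanesulfonate
Conditions: KN(SiMe3)2, THF, −78 °C; PhNTf2, −78 → 0 °C
Reagents that add atoms: N-phenylbis(trifluoromethanesulfonimide), O=S(=O)(N(c1ccccc1)S(=O)(=O)C(F)(F)F)C(F)(F)F
Why: Enol triflate formation from the potassium enolate; deprotonation is possible only at the methyl-bearing α-carbon, giving the tetrasubstituted triflate as known for 2,2,6-trimethylcyclohexanone.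

Step 4
Reactants: 4 6,6,8-trimethyl-1,4-dioxaspiro[4.5]dec-7-en-7-yl trifluoromethanesulfonate
Product: 6 1-(6,6,8-trimethyl-1,4-dioxaspiro[4.5]dec-7-en-7-yl)ethan-1-one, via ethoxydiene 5 (not isolated)
Conditions: CH2=C(OEt)SnBu3, Pd(PPh3)4 (5 mol %), LiCl, CuI (10 mol %), THF, 65 °C; then 0.5 M HCl, THF, 0 °C
Reagents that add atoms: tributyl(1-ethoxyvinyl)stannane, CCCC[Sn](CCCC)(CCCC)C(=C)OCC; water, O
Why: Stille coupling of a hindered cyclohexenyl triflate with an α-alkoxyvinylstannane as acetyl anion equivalent; the enol ether should hydrolyse at 0 °C far faster than the dioxolane.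

Step 5
Reactants: 6 1-(6,6,8-trimethyl-1,4-dioxaspiro[4.5]dec-7-en-7-yl)ethan-1-one
Product: 7 tert-butyl(dimethyl){[1-(6,6,8-trimethyl-1,4-dioxaspiro[4.5]dec-7-en-7-yl)ethenyl]oxy}silane
Conditions: TBSOTf, Et3N, CH2Cl2, 0 °C
Reagents that add atoms: tert-butyldimethylsilyl trifluoromethanesulfonate, CC(C)(C)[Si](C)(C)OS(=O)(=O)C(F)(F)F
Why: Soft enolisation of a methyl ketone with silyl triflate and amine gives the 2-silyloxydiene by deprotonation of the methyl group; the carbonyl of 6 is twisted out of conjugation, so it should behave as a simple methyl ketone.

Step 6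
Reactants: 8 but-3-ynoic acid; 9 oxazolidin-2-one
Product: 12 3-(buta-2,3-dienoyl)oxazolidin-2-one, via mixed pivalic anhydride 10 (not isolated), via butynoyl imide 11 (not isolated)
Conditions: t-BuCOCl, Et3N, THF, −20 °C; then 9, LiCl, −20 → 23 °C
Reagents that add atoms: none
Why: N-acylation of the oxazolidinone through the mixed pivalic anhydride; the doubly activated propargylic CH2 of 11 is isomerised by Et3N to the conjugated allene.

Step 7
Reactants: 7 tert-butyl(dimethyl){[1-(6,6,8-trimethyl-1,4-dioxaspiro[4.5]dec-7-en-7-yl)ethenyl]oxy}silane; 12 3-(buta-2,3-dienoyl)oxazolidin-2-one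
Product: 13 3-[6-(tert-butyldimethylsilyloxy)-3,3-(ethylenedioxy)-9-epi-drima-5,8(12)-dien-11-oyl]oxazolidin-2-one (9βH, acyl group α, 10β-methyl)
Conditions: [Cu((R,R)-t-Bu-box)](SbF6)2 (10 mol %, from CuCl2, ligand and AgSbF6), 4 Å molecular sieves, CH2Cl2, −40 → 0 °C
Reagents that add atoms: none
Why: The dicationic copper complex chelates both imide carbonyls of 12 and activates the allene's conjugated π bond; the silyl enol ether terminus C7 of 7 bonds to the central allene carbon C8 first and C9 then closes onto C10 in a concerted but strongly asynchronous [4+2] cycloaddition. The closest known reaction type is the copper bis(oxazoline)-catalysed enantioselective Diels–Alder reaction of chelating N-enoyl oxazolidinones, together with Lewis-acid cycloadditions of allenic acyl dienophiles to 2-silyloxydienes. Ring B is closed as a six-membered ring by intermolecular [4+2] union, suprafacial on both partners. C9 is set by the catalyst: in the square-planar s-cis chelate a tert-butyl group of the (R,R) ligand covers the Re face of the α-carbon, so C10 bonds to its Si face. C10 is set relative to C9 by the endo orientation of the chelated acyl group, which puts C11 cis to the outside substituent (C1) and trans to the inside methyl of the diene terminus, the 9-epi relationship. Regiochemistry is secured twice, by the silyloxy group (largest HOMO coefficient on C7) and by the two alkyl groups on C10. Only the conjugated allene π bond reacts, which leaves C12 as the exocyclic methylene.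

Step 8
Reactants: 13 3-[6-(tert-butyldimethylsilyloxy)-3,3-(ethylenedioxy)-9-epi-drima-5,8(12)-dien-11-oyl]oxazolidin-2-one
Product: 14 6-(tert-butyldimethylsilyloxy)-3,3-(ethylenedioxy)-9-epi-drima-5,8(12)-dien-11-ol (9βH, CH2OH α)
Conditions: LiBH4, MeOH (1 equiv), Et2O, 0 °C
Reagents that add atoms: none
Why: Reductive cleavage of an N-acyloxazolidinone at the exocyclic carbonyl gives the primary alcohol and leaves silyl enol ether, ketal and olefins alone; it is done now so that the acidified C9–H of the imide is gone before step 9.

Step 9
Reactants: 14 6-(tert-butyldimethylsilyloxy)-3,3-(ethylenedioxy)-9-epi-drima-5,8(12)-dien-11-ol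
Product: 16 11-hydroxy-9-epi-drim-7-ene-3,6-dione (5αH, 9βH, trans-decalin), via unconjugated diketone 15 (not isolated)
Conditions: 2 M HCl, THF, 23 → 40 °C
Reagents that add atoms: water, O
Why: Acid hydrolyses the silyl enol ether and the dioxolane; β,γ-unsaturated ketone 15 moves its exocyclic olefin into conjugation through the C6 dienol, which fixes it at C7=C8. Enolisation toward C5 equilibrates the ring fusion to the more stable trans-decalin (5αH).

Step 10
Reactants: 16 11-hydroxy-9-epi-drim-7-ene-3,6-dione
Product: 17 9-epi-drim-7-ene-3β,6β,11-triol (5αH, 9βH)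
Conditions: NaBH4, CeCl3·7H2O, MeOH, −40 → 0 °C
Reagents that add atoms: none
Why: Luche reduction, 1,2-selective at the enone; hydride should add to both carbonyls from the α-face because the axial 4β- and 10β-methyl groups block the β-face. This gives the equatorial 3β-alcohol of the target and an axial 6β-alcohol that is removed in step 12.

Step 11
Reactants: 17 9-epi-drim-7-ene-3β,6β,11-triol; 18 isofraxidin (7-hydroxy-6,8-dimethoxycoumarin)
Product: 19 7-[(3β,6β-dihydroxy-9-epi-drim-7-en-11-yl)oxy]-6,8-dimethoxycoumarin
Conditions: PPh3, DIAD, THF, 0 → 23 °C
Reagents that add atoms: none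
Why: Mitsunobu etherification; the acidic 7-OH of 18 is a good pronucleophile, and only the primary C11–OH should be activated, since the neopentyl-type 3β-OH and the doubly 1,3-diaxial 6β-OH are shielded. No stereocentre is touched.

Step 12
Reactants: 19 7-[(3β,6β-dihydroxy-9-epi-drim-7-en-11-yl)oxy]-6,8-dimethoxycoumarin
Product: 20 7-[(3β-hydroxy-9-epi-drim-7-en-11-yl)oxy]-6,8-dimethoxycoumarin
Conditions: Et3SiH, BF3·OEt2, CH2Cl2, −78 → −40 °C
Reagents that add atoms: none
Why: Ionic hydrogenolysis of an allylic alcohol; BF3 ionises the 6β-OH to the C6–C7–C8 allyl cation and the silane should deliver hydride to the secondary terminus C6 from the open α-face, since C8 is tertiary and shielded by C11 and the C10 methyl. The C7=C8 olefin is kept, and the non-allylic 3β-OH, the aryl ethers and the lactone should not ionise at this temperature.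

Step 13
Reactants: 20 7-[(3β-hydroxy-9-epi-drim-7-en-11-yl)oxy]-6,8-dimethoxycoumarin
Product: 21 7-{[(3S,5R,9R,10S)-3-acetoxy-9-epi-drim-7-en-11-yl]oxy}-6,8-dimethoxycoumarin (CNP0285931.2)
Conditions: Ac2O, pyridine, DMAP (cat.), CH2Cl2, 23 °C
Reagents that add atoms: acetic anhydride, CC(=O)OC(C)=O
Why: DMAP-catalysed acetylation of the only remaining hydroxyl under conditions the coumarin tolerates.

## Compound list

1 | 2,2-dimethylcyclohexane-1,3-dione | CC1(C)C(=O)CCCC1=O | starting material
2 | 6,6-dimethyl-1,4-dioxaspiro[4.5]decan-7-one | CC1(C)C(=O)CCCC12OCCO2 | intermediate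
3 | 6,6,8-trimethyl-1,4-dioxaspiro[4.5]decan-7-one (racemic) | CC1CCC2(OCCO2)C(C)(C)C1=O | intermediate
4 | 6,6,8-trimethyl-1,4-dioxaspiro[4.5]dec-7-en-7-yl trifluoromethanesulfonate | CC1=C(OS(=O)(=O)C(F)(F)F)C(C)(C)C2(OCCO2)CC1 | intermediate
5 | 7-(1-ethoxyethenyl)-6,6,8-trimethyl-1,4-dioxaspiro[4.5]dec-7-ene | C=C(OCC)C1=C(C)CCC2(OCCO2)C1(C)C | intermediate (not isolated)
6 | 1-(6,6,8-trimethyl-1,4-dioxaspiro[4.5]dec-7-en-7-yl)ethan-1-one | CC(=O)C1=C(C)CCC2(OCCO2)C1(C)C | intermediate
7 | tert-butyl(dimethyl){[1-(6,6,8-trimethyl-1,4-dioxaspiro[4.5]dec-7-en-7-yl)ethenyl]oxy}silane | C=C(O[Si](C)(C)C(C)(C)C)C1=C(C)CCC2(OCCO2)C1(C)C | intermediate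
8 | but-3-ynoic acid | C#CCC(=O)O | starting material
9 | oxazolidin-2-one | O=C1NCCO1 | starting material
10 | but-3-ynoic pivalic anhydride | C#CCC(=O)OC(=O)C(C)(C)C | intermediate (not isolated)
11 | 3-(but-3-ynoyl)oxazolidin-2-one | C#CCC(=O)N1CCOC1=O | intermediate (not isolated)
12 | 3-(buta-2,3-dienoyl)oxazolidin-2-one | C=C=CC(=O)N1CCOC1=O | intermediate
13 | 3-[6-(tert-butyldimethylsilyloxy)-3,3-(ethylenedioxy)-9-epi-drima-5,8(12)-dien-11-oyl]oxazolidin-2-one (9βH, 10β-methyl) | O=C1OCCN1C(=O)[C@@H]1C(=C)CC(O[Si](C)(C)C(C)(C)C)=C2C(C)(C)C3(OCCO3)CC[C@]12C | intermediate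
14 | 6-(tert-butyldimethylsilyloxy)-3,3-(ethylenedioxy)-9-epi-drima-5,8(12)-dien-11-ol | OC[C@@H]1C(=C)CC(O[Si](C)(C)C(C)(C)C)=C2C(C)(C)C3(OCCO3)CC[C@]12C | intermediate
15 | 11-hydroxy-9-epi-drim-8(12)-ene-3,6-dione (C5 epimers) | OC[C@@H]1C(=C)CC(=O)C2C(C)(C)C(=O)CC[C@]12C | intermediate (not isolated)
16 | 11-hydroxy-9-epi-drim-7-ene-3,6-dione (5αH) | OC[C@@H]1C(C)=CC(=O)[C@H]2C(C)(C)C(=O)CC[C@]12C | intermediate
17 | 9-epi-drim-7-ene-3β,6β,11-triol | OC[C@@H]1C(C)=C[C@@H](O)[C@H]2C(C)(C)[C@@H](O)CC[C@]12C | intermediate
18 | isofraxidin (7-hydroxy-6,8-dimethoxycoumarin) | COc1cc2ccc(=O)oc2c(OC)c1O | starting material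
19 | 7-[(3β,6β-dihydroxy-9-epi-drim-7-en-11-yl)oxy]-6,8-dimethoxycoumarin | COc1cc2ccc(=O)oc2c(OC)c1OC[C@@H]1C(C)=C[C@@H](O)[C@H]2C(C)(C)[C@@H](O)CC[C@]12C | intermediate
20 | 7-[(3β-hydroxy-9-epi-drim-7-en-11-yl)oxy]-6,8-dimethoxycoumarin | COc1cc2ccc(=O)oc2c(OC)c1OC[C@@H]1C(C)=CC[C@H]2C(C)(C)[C@@H](O)CC[C@]12C | intermediate
21 | 7-{[(3S,5R,9R,10S)-3-acetoxy-9-epi-drim-7-en-11-yl]oxy}-6,8-dimethoxycoumarin | COc1cc2ccc(=O)oc2c(OC)c1OC[C@@H]1C(C)=CC[C@H]2C(C)(C)[C@@H](OC(C)=O)CC[C@]12C | target

## Step count and risks

Total: 13 steps. Longest linear sequence: 12 steps (steps 1–5 and 7–13, from 1 to 21).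

**Step 7 (key step).** The most likely failure is a fully stepwise course. After the C7–C8 bond forms, the open intermediate may close at C6 to a cyclobutane, close through C12 to the conjugated alkylidene isomer, or lose silicon to give back ketone 6 beside a simple Michael adduct. Endo and facial selectivity would then be decided without the organisation of a cycloaddition transition state, and the copper centre may also be tied up by the ketal oxygens. The fallback is auxiliary control with a stoichiometric aluminium Lewis acid, setting out from 8 and 7. Acid 8 is coupled as in step 6 with commercial (S)-4-benzyloxazolidin-2-one to give (S)-4-benzyl-3-(buta-2,3-dienoyl)oxazolidin-2-one F1. With Et2AlCl in CH2Cl2 at −78 °C, diene 7 should add to the face of the chelated s-cis dienophile opposite the benzyl group (the Si face of the α-carbon, as required) to give the auxiliary-bearing adduct F2. LiBH4 cleavage of F2 returns the route at 14.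

**Step 12.** Three failures are possible: hydride delivery at C8, which gives the C6=C7 olefin and an uncontrolled C8 centre; proton loss from the cation to a ring B diene; or acid-induced drift of the product olefin to C8=C9, which destroys C9. The fallback removes the C6 oxygen at the ketone level without an allyl cation and sets out from 16.
- NaBH4 at −78 °C should reduce only the unhindered saturated C3 ketone, giving 3β,11-dihydroxy-9-epi-drim-7-en-6-one F3.
- Ethane-1,2-dithiol with BF3·OEt2 converts the enone carbonyl into the 6,6-ethylenedithio derivative F4.
- Raney Ni in ethanol removes sulfur with the olefin in place, giving 9-epi-drim-7-ene-3β,11-diol F5.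
- Mitsunobu coupling of F5 with 18 as in step 11 returns the route at 20.

**Step 9.** Equilibration at C5 may be incomplete, and forcing it invites enolisation through the extended dienol toward C9, which would erode the configuration set in step 7. The fallback separates the three events, avoids protic acid while the enone forms, and sets out from 14. Bu4NF buffered with AcOH in THF at 0 °C releases the C6 enolate, and DBU in CH2Cl2 completes conjugation and C5 equilibration, giving 3,3-(ethylenedioxy)-11-hydroxy-9-epi-drim-7-en-6-one F6. The dioxolane is then removed with pyridinium p-toluenesulfonate in wet acetone, returning the route at 16.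

**Step 11.** Redox condensation at the β-branched, axial C11 carbinol may be slow, so that the activated alcohol eliminates or the reagents are consumed unproductively. The fallback replaces the one-pot activation by a sulfonate and an SN2 displacement and sets out from 17. MsCl and Et3N at −20 °C should sulfonylate only the primary hydroxyl, giving 3β,6β-dihydroxy-9-epi-drim-7-en-11-yl methanesulfonate F7. Its displacement by the caesium phenoxide of 18 (Cs2CO3, DMF, 60 °C) returns the route at 19.

**Step 8.** Hydride may attack the ring carbamate carbonyl, because the acyl carbon sits next to the quaternary C10; this would open the oxazolidinone instead of releasing the alcohol. The fallback sets out from 13. LiOH and H2O2 in aqueous THF at 0 °C, which attack the exocyclic carbonyl selectively, give 6-(tert-butyldimethylsilyloxy)-3,3-(ethylenedioxy)-9-epi-drima-5,8(12)-dien-11-oic acid F8. LiAlH4 in THF at 0 °C reduces F8 and returns the route at 14.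

## Further compounds

F1 | step 7 | (S)-4-benzyl-3-(buta-2,3-dienoyl)oxazolidin-2-one | C=C=CC(=O)N1[C@@H](Cc2ccccc2)COC1=O
F2 | step 7 | (S)-4-benzyl-3-[6-(tert-butyldimethylsilyloxy)-3,3-(ethylenedioxy)-9-epi-drima-5,8(12)-dien-11-oyl]oxazolidin-2-one | O=C1OC[C@H](Cc2ccccc2)N1C(=O)[C@@H]1C(=C)CC(O[Si](C)(C)C(C)(C)C)=C2C(C)(C)C3(OCCO3)CC[C@]12C
F3 | step 12 | 3β,11-dihydroxy-9-epi-drim-7-en-6-one | OC[C@@H]1C(C)=CC(=O)[C@H]2C(C)(C)[C@@H](O)CC[C@]12C
F4 | step 12 | 6,6-(ethylenedithio)-9-epi-drim-7-ene-3β,11-diol | OC[C@@H]1C(C)=CC3(SCCS3)[C@H]2C(C)(C)[C@@H](O)CC[C@]12C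
F5 | step 12 | 9-epi-drim-7-ene-3β,11-diol | OC[C@@H]1C(C)=CC[C@H]2C(C)(C)[C@@H](O)CC[C@]12C
F6 | step 9 | 3,3-(ethylenedioxy)-11-hydroxy-9-epi-drim-7-en-6-one | OC[C@@H]1C(C)=CC(=O)[C@H]2C(C)(C)C3(OCCO3)CC[C@]12C
F7 | step 11 | 3β,6β-dihydroxy-9-epi-drim-7-en-11-yl methanesulfonate | CS(=O)(=O)OC[C@@H]1C(C)=C[C@@H](O)[C@H]2C(C)(C)[C@@H](O)CC[C@]12C
F8 | step 8 | 6-(tert-butyldimethylsilyloxy)-3,3-(ethylenedioxy)-9-epi-drima-5,8(12)-dien-11-oic acid | OC(=O)[C@@H]1C(=C)CC(O[Si](C)(C)C(C)(C)C)=C2C(C)(C)C3(OCCO3)CC[C@]12C
A1 | alternative 1 | trans-fused decalin silyl enol ether with 9α-methyl ester | COC(=O)[C@@H]1[C@@H](C)C(O[Si](CC)(CC)CC)=C[C@H]2C(C)(C)[C@@H](O[Si](C)(C)C(C)(C)C)CC[C@]12C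
A2 | alternative 2 | 9-epi-drimane-11,7α-olide 3β-silyl ether | O=C1[C@@H]2[C@@H](C)[C@H](O1)C[C@H]3C(C)(C)[C@@H](O[Si](C)(C)C(C)(C)C)CC[C@]23C
A3 | alternative 3 | 2-hydroxy-3,5-dimethoxy-4-(terpenyloxy)benzaldehyde diethyl acetal | CCOC(OCC)c1cc(OC)c(OC[C@@H]2C(C)=CC[C@H]3C(C)(C)[C@@H](O[Si](C)(C)C(C)(C)C)CC[C@]23C)c(OC)c1O
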